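## The problem

Hypothamnolic acid (17) is a depside with no stereocentre, so the task is entirely one of regiochemistry and of telling similar oxygen functions apart. Ring A is pentasubstituted (C1 OMe, C2 H, C3 CH3, C4 depside C=O, C5 OH, C6 CO2H). Ring B is hexasubstituted (C1′ CO2H, C2′ OH, C3′ CH3, C4′ OH, C5′ O-acyl, C6′ CH3). The ester joins a carboxyl flanked by C3–CH3 and C5–OH to a phenol oxygen flanked by C6′–CH3 and C4′–OH, so a direct acylation is hindered on both partners. Five ring oxygens must be distinguished (one methyl ether, one acylated oxygen, three free phenols), and two carboxyls must end free. The aryl ester does not tolerate strong base, and the free C4′–OH next to the C5′ acyloxy group invites acyl migration. Both salicylic-type acids can decarboxylate on heating or in strong acid, and deprotected ring B is easily oxidized, so the last operations must be neutral and mild. The feature that opens the route is the orsellinate pattern of ring A: carbonyl on C4, oxygens on C5 and C1, methyl on C3, and the C6 carboxyl on the carbon between the two oxygens. Ring atoms C4, C5, C6, C1, C2, C3 therefore map onto C2–C7 of a 3,5,7-trioxooctanoate carrying a carboxyl on its C4, and that chain can carry the ring B ester before ring A exists.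

## Retrosynthesis

**17 from 16.** The four O–benzyl bonds are cut (two ethers on ring B, two esters). One neutral hydrogenolysis frees all four groups and leaves the aryl ester and the methyl ether alone. Ring B thus keeps its C4′ oxygen masked until no base or Lewis acid follows, which closes the acyl-migration pathway.

**16 from 15.** The O–CH3 bond at C1 is cut. The C1 oxygen starts as a chain ketone, so the methyl group can only be added after ring closure. In 15 the C5 hydroxyl lies between two carbonyl-bearing carbons, while the C1 hydroxyl has one such neighbour and C2–H on the other side. The forward step must monoalkylate the less hindered phenol.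

**15 from 13 (key disconnection).** The C3–C4 bond of ring A is cut, which opens the ring to the aryl triketo ester 13. The neighbouring cut, the ester C–O bond, would require acylation of a hindered phenol by a hindered acid. Cutting the ring instead removes the arene altogether. The forward reaction is an aldol closure through carbinol 14 followed by dehydration. It must be preferred over Claisen closure onto the aryl ester.

**13 from 11 and 6.** The ester O–C(acyl) bond is cut, but at a stage where the acyl carbon is the sp carbon of acylketene 12, released thermally from dioxinone 11. Addition of the O–H of 6 across a ketene is far less sensitive to ortho substituents than any acyl substitution. The forward step must favour intermolecular capture over capture by the chain's own enol oxygen.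

**11 from 9 and 10; 9 from 7 and 8.** Two C–C bonds at the future C6 are cut: its ester carbon comes from 8 and its acetoacetyl group from 10. The dioxinone of 7 masks the future depside carbonyl and leaves only one acidic carbon in 9. The acetoacetyl group can therefore enter only at the correct site; in an open 3-oxoglutarate diester two sites would compete.

**6 from 1 through 2, 3, 4 and 5.** The C5′–O bond is cut by way of a formyl group and a Baeyer–Villiger oxidation (formate 5). Compound 1 already holds every carbon of ring B and has a single free ring position, so formylation of ester 2 to 3 is unambiguous. Benzylation to 4 before the oxidation leaves exactly one free phenol in 6.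

## Roads not taken

**Alternative 1:** The cut removes both carboxyl carbons (C6–C and C1′–C); each returns as a formyl group that is then oxidized.
- Forward key step: the unprotected depside A2 (2,4-dihydroxy-3,6-dimethylphenyl 2-hydroxy-4-methoxy-6-methylbenzoate) undergoes a twofold Rieche formylation ortho to its phenols to give dialdehyde A1. A twofold aldehyde oxidation of A1 would give 17.
- Merits: no protecting group in the key step; ring B of A2 has one free carbon; the methyl ether is present from the start; probably the shortest sequence.
- Weak points: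
  - A2 still contains the depside bond, so the hindered esterification and the choice of one hydroxyl out of three on the ring B partner are only moved earlier.
  - Ring A of A2 has two free carbons, C6 (ortho to the phenol) and C2 (para to it). The selectivity rests on phenoxide direction alone.
  - A strong Lewis acid meets a free C4′–OH next to the C5′ acyloxy group, which risks acyl migration or cleavage.
  - Two electron-rich hydroxy aldehydes must be oxidized beside an unprotected, oxidizable ring B.
- Comparison: this road is shorter. The chosen plan sets against it a ring A whose substitution follows from the chain, an ester formed on an unhindered ketene carbon, and ring B oxygens masked until the final neutral step.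

**Alternative 2:** The cut is at C5′–C6′ and C1′–C2′ of ring B.
- Forward key step: a Diels–Alder reaction of bis-silyl dienolate A4 (a 1-benzyloxy-2-methyl-1,3-bis(trimethylsilyloxy)buta-1,3-diene whose C4 carries the complete ring A aroyloxy group) with benzyl but-2-ynoate A5. Aromatization with loss of the benzyloxy group and of silicon gives A3, and one hydrogenolysis of A3 would give 17.
- Merits: the C5′–O bond can be made by alkylating the ring A carboxylate, not by hindered acylation; all ring B substituents are set at once; only one step follows the key step.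
- Weak points:
  - The complete ring A acid, with its oxygens already differentiated, must be built separately first, and it carries the same methylation question.
  - A5 is an internal alkynoate with a methyl group on its β carbon (future C6′) and is a sluggish dienophile.
  - At the temperatures needed, A4 can undergo silyl shifts or migration of the acyl group to the neighbouring C4′ oxygen.
- Comparison: after the key step this road is better (one step against two, no selective methylation on the depside). Overall it is longer. The chosen plan sets against it a ring B phenol reached in four steps from 1 and a ring closure that is ionic and intramolecular.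

**Alternative 3:** The cut is at C2–C3 and C4–C5 of ring A.
- Forward key step: diene A8 (benzyl 2-[(benzyloxy)(trimethylsilyloxy)methylidene]-3-methoxybut-3-enoate) and the ring B aryl but-2-ynoate A7 (the but-2-ynoate of 6) are heated. The adduct aromatizes with loss of the benzyloxy group and of silicon to A6, which is the same compound as 16.
- Merits: it shares phenol 6; the depside ester comes from an unhindered ynoic acid; the C1 methoxy group is in the diene, so no selective methylation is needed; it would be one or two steps shorter than the chosen plan.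
- Weak points:
  - A7 has a methyl group on the β carbon (future C3).
  - A8 has an ester on its central carbon (future C6), which lowers the diene energy and crowds the s-cis form.
  - The cycloaddition is intermolecular and both partners are deactivated; regiochemistry rests on polarization only.
  - A8 is sensitive to silyl shift and hydrolysis, and close precedent for so substituted a pair is lacking.
- Comparison: this road is better in step count and on the methyl ether. The chosen plan sets against it a ring closure in which every ring carbon is already placed by the chain and the new bond forms intramolecularly at or below room temperature. The price is the selective methylation of step 9.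

Key step: step 8

Remark on the chemistry: 13 is a mixture of keto and enol tautomers and is drawn as one enol. Carbinol 14 is a transient mixture of diastereomers whose stereocentres disappear in the same step. The target has no stereocentre.

## Route

Step 1
Reactants: 1 2,4-dihydroxy-3,6-dimethylbenzoic acid
Product: 2 benzyl 2,4-dihydroxy-3,6-dimethylbenzoate
Conditions: BnBr (1.05 equiv), KHCO3, DMF, 40 °C
Reagents that add atoms: benzyl bromide, BrCc1ccccc1
Why: Carboxylate O-alkylation (SN2 esterification); hydrogencarbonate ionizes only the carboxylic acid, so the two chelated phenols should stay free.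

Step 2
Reactants: 2 benzyl 2,4-dihydroxy-3,6-dimethylbenzoate
Product: 3 benzyl 5-formyl-2,4-dihydroxy-3,6-dimethylbenzoate
Conditions: Cl2CHOMe, TiCl4, CH2Cl2, −10 to 0 °C; then aq. HCl
Reagents that add atoms: dichloromethyl methyl ether, COC(Cl)Cl; water, O
Why: Rieche formylation; C5′ is the only unsubstituted ring carbon and lies ortho to the C4′ phenol and para to the C2′ phenol, so the site is fixed, and aqueous work-up hydrolyses the chloro ether to the aldehyde.

Step 3
Reactants: 3 benzyl 5-formyl-2,4-dihydroxy-3,6-dimethylbenzoate
Product: 4 benzyl 2,4-bis(benzyloxy)-5-formyl-3,6-dimethylbenzoate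
Conditions: BnBr (2.4 equiv), K2CO3, DMF, 60 °C
Reagents that add atoms: benzyl bromide, BrCc1ccccc1
Why: Williamson etherification of both chelated phenols under forcing but standard conditions; it ensures that only one phenol is free after step 4.

Step 4
Reactants: 4 benzyl 2,4-bis(benzyloxy)-5-formyl-3,6-dimethylbenzoate
Product: 6 benzyl 2,4-bis(benzyloxy)-5-hydroxy-3,6-dimethylbenzoate, via aryl formate 5 (not isolated)
Conditions: mCPBA, CH2Cl2, 0 °C to rt; then MeOH, K2CO3 (cat.), 0 °C
Reagents that add atoms: 3-chloroperoxybenzoic acid (mCPBA), O=C(OO)c1cccc(Cl)c1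
Why: Baeyer–Villiger (Dakin-type) oxidation; the aryl group with ortho and para benzyloxy substituents should migrate in preference to hydride, and the formate is cleaved by brief methanolysis that the di-ortho-substituted benzyl benzoate is too hindered to share.

Step 5
Reactants: 7 2,2,6-trimethyl-4H-1,3-dioxin-4-one; 8 benzyl chloroformate
Product: 9 benzyl 2-(2,2-dimethyl-4-oxo-4H-1,3-dioxin-6-yl)acetate
Conditions: 7 (2 equiv), LiN(SiMe3)2 (2 equiv), THF, −78 °C; then 8 (1 equiv), −78 °C; dilute aq. HCl
Reagents that add atoms: none
Why: Vinylogous (γ-selective) C-acylation of the lithium dienolate of the dioxinone with a chloroformate; two equivalents of dienolate are used because 9 is more acidic than 7.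

Step 6
Reactants: 9 benzyl 2-(2,2-dimethyl-4-oxo-4H-1,3-dioxin-6-yl)acetate; 10 diketene
Product: 11 benzyl 2-(2,2-dimethyl-4-oxo-4H-1,3-dioxin-6-yl)-3,5-dioxohexanoate
Conditions: NaH (1.05 equiv), THF, 0 °C; then 10 (1.1 equiv), −20 to 0 °C; cold 1 M HCl
Reagents that add atoms: none
Why: C-acetoacetylation of a stabilized sodium enolate by acyl–oxygen opening of diketene, as with malonate enolates; the methylene between the ester and the dioxinone is the only acidic carbon, and a cold acidic quench avoids premature cyclization of the product enolate.

Step 7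
Reactants: 11 benzyl 2-(2,2-dimethyl-4-oxo-4H-1,3-dioxin-6-yl)-3,5-dioxohexanoate; 6 benzyl 2,4-bis(benzyloxy)-5-hydroxy-3,6-dimethylbenzoate
Product: 13 benzyl 2,4-bis(benzyloxy)-5-({4-[(benzyloxy)carbonyl]-3,5,7-trioxooctanoyl}oxy)-3,6-dimethylbenzoate (drawn as one enol), via acylketene 12 (not isolated)
Conditions: 11 (1.5 equiv), 6 (1 equiv), toluene (0.3 M), 110 °C, 30 min; concentrate and use crude
Reagents that add atoms: none
Why: Thermal retro-[4+2] of the dioxinone releases the acylketene, and the phenol O–H adds across it (acylketene capture), an addition that tolerates two ortho substituents; the cheap partner 11 is used in excess and the solution kept concentrated so that capture by 6 can outrun capture by the chain's own enol oxygen.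

Step 8
Reactants: 13 benzyl 2,4-bis(benzyloxy)-5-({4-[(benzyloxy)carbonyl]-3,5,7-trioxooctanoyl}oxy)-3,6-dimethylbenzoate
Product: 15 benzyl 2,4-bis(benzyloxy)-5-({3-[(benzyloxy)carbonyl]-2,4-dihydroxy-6-methylbenzoyl}oxy)-3,6-dimethylbenzoate, via cyclic aldol adduct 14 (not isolated)
Conditions: Et3N (3 equiv), CH2Cl2, 0 °C to rt; then HCl (4 M in dioxane), rt
Reagents that add atoms: none
Why: Et3N deprotonates the chain, and the carbon between the aryl ester and the C5 carbonyl (ring A C4) adds as a β-keto ester enolate to the C3 methyl ketone in a 6-(enolexo)-exo-trig aldol closure, allowed by the Baldwin enolate rules, giving carbinol 14. HCl then eliminates water and the C1 and C5 carbonyls enolize, so ring A should form irreversibly as resorcylate 15. The closest known reaction type is the base-then-acid aldol aromatization of 3,5,7-triketo esters to resorcylates after acylketene capture from dioxinones, the laboratory form of the orsellinic acid folding. The two stereocentres of 14 (C3 and C4) are uncontrolled and vanish on aromatization, so none has to be set. The selectivity needed is C3–C4 aldol closure over Claisen closure of C2 onto the aryl ester with loss of the ring B phenoxide, over aldol attack of the terminal methyl on the C5 carbonyl, and over O-cyclization to pyranones. The substrate should secure this because the C6 benzyl ester holds the C5 and C1 carbonyls in a chelated enol, leaving the C3 ketone as the only ketone-like electrophile and lowering carbanion character at C2; because the aryl ester carbonyl is shielded by the C6′ methyl and C4′ benzyloxy groups of ring B; and because the terminal methyl is the least acidic carbon of the chain. A weak amine base at 0 °C and acid-driven dehydration keep the phenoxide-expelling pathway slow.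

Step 9
Reactants: 15 benzyl 2,4-bis(benzyloxy)-5-({3-[(benzyloxy)carbonyl]-2,4-dihydroxy-6-methylbenzoyl}oxy)-3,6-dimethylbenzoate
Product: 16 benzyl 2,4-bis(benzyloxy)-5-({3-[(benzyloxy)carbonyl]-2-hydroxy-4-methoxy-6-methylbenzoyl}oxy)-3,6-dimethylbenzoate
Conditions: MeI (1.1 equiv), K2CO3 (1.1 equiv), acetone, rt
Reagents that add atoms: iodomethane, CI
Why: Williamson methylation; the C1 hydroxyl has one ortho carbonyl and an ortho hydrogen, whereas the C5 hydroxyl sits between two carbonyl groups and is hindered and doubly chelated, so limited MeI should alkylate C1–OH, as in the 4-O-methylation of 3-acyl-2,4-dihydroxybenzoates.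

Step 10
Reactants: 16 benzyl 2,4-bis(benzyloxy)-5-({3-[(benzyloxy)carbonyl]-2-hydroxy-4-methoxy-6-methylbenzoyl}oxy)-3,6-dimethylbenzoate
Product: 17 hypothamnolic acid, 5-[(3-carboxy-2-hydroxy-4-methoxy-6-methylbenzoyl)oxy]-2,4-dihydroxy-3,6-dimethylbenzoic acid
Conditions: H2 (1 atm), 10% Pd/C, EtOAc/THF, rt
Reagents that add atoms: none
Why: Hydrogenolysis of two benzyl ethers and two benzyl esters under neutral conditions; the aryl ester and methyl ether are inert, and neutrality at room temperature should prevent acyl migration to the freed C4′ hydroxyl and decarboxylation.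

## Compound list

1 | 2,4-dihydroxy-3,6-dimethylbenzoic acid | Cc1cc(O)c(C)c(O)c1C(=O)O | starting material
2 | benzyl 2,4-dihydroxy-3,6-dimethylbenzoate | Cc1cc(O)c(C)c(O)c1C(=O)OCc1ccccc1 | intermediate
3 | benzyl 5-formyl-2,4-dihydroxy-3,6-dimethylbenzoate | Cc1c(C=O)c(O)c(C)c(O)c1C(=O)OCc1ccccc1 | intermediate
4 | benzyl 2,4-bis(benzyloxy)-5-formyl-3,6-dimethylbenzoate | Cc1c(C=O)c(OCc2ccccc2)c(C)c(OCc2ccccc2)c1C(=O)OCc1ccccc1 | intermediate
5 | benzyl 2,4-bis(benzyloxy)-5-(formyloxy)-3,6-dimethylbenzoate | Cc1c(OC=O)c(OCc2ccccc2)c(C)c(OCc2ccccc2)c1C(=O)OCc1ccccc1 | intermediate (not isolated)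
6 | benzyl 2,4-bis(benzyloxy)-5-hydroxy-3,6-dimethylbenzoate | Cc1c(O)c(OCc2ccccc2)c(C)c(OCc2ccccc2)c1C(=O)OCc1ccccc1 | intermediate
7 | 2,2,6-trimethyl-4H-1,3-dioxin-4-one | CC1=CC(=O)OC(C)(C)O1 | starting material
8 | benzyl chloroformate | O=C(Cl)OCc1ccccc1 | starting material
9 | benzyl 2-(2,2-dimethyl-4-oxo-4H-1,3-dioxin-6-yl)acetate | CC1(C)OC(=O)C=C(CC(=O)OCc2ccccc2)O1 | intermediate
10 | diketene (4-methylideneoxetan-2-one) | C=C1CC(=O)O1 | starting material
11 | benzyl 2-(2,2-dimethyl-4-oxo-4H-1,3-dioxin-6-yl)-3,5-dioxohexanoate | CC(=O)CC(=O)C(C(=O)OCc1ccccc1)C1=CC(=O)OC(C)(C)O1 | intermediate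
12 | benzyl 3,5-dioxo-2-(3-oxoprop-2-enoyl)hexanoate (acylketene) | CC(=O)CC(=O)C(C(=O)OCc1ccccc1)C(=O)C=C=O | intermediate (not isolated)
13 | benzyl 2,4-bis(benzyloxy)-5-({4-[(benzyloxy)carbonyl]-3,5,7-trioxooctanoyl}oxy)-3,6-dimethylbenzoate, drawn as one enol | CC(=O)CC(=O)/C(C(=O)OCc1ccccc1)=C(\O)CC(=O)Oc1c(C)c(C(=O)OCc2ccccc2)c(OCc2ccccc2)c(C)c1OCc1ccccc1 | intermediate
14 | cyclic aldol adduct, the ring B aryl 3-[(benzyloxy)carbonyl]-2,6-dihydroxy-6-methyl-4-oxocyclohex-2-ene-1-carboxylate (one tautomer, mixture of diastereomers, stereocentres not defined) | CC1(O)CC(=O)C(C(=O)OCc2ccccc2)=C(O)C1C(=O)Oc1c(C)c(C(=O)OCc2ccccc2)c(OCc2ccccc2)c(C)c1OCc1ccccc1 | intermediate (not isolated)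
15 | benzyl 2,4-bis(benzyloxy)-5-({3-[(benzyloxy)carbonyl]-2,4-dihydroxy-6-methylbenzoyl}oxy)-3,6-dimethylbenzoate | Cc1cc(O)c(C(=O)OCc2ccccc2)c(O)c1C(=O)Oc1c(C)c(C(=O)OCc2ccccc2)c(OCc2ccccc2)c(C)c1OCc1ccccc1 | intermediate
16 | benzyl 2,4-bis(benzyloxy)-5-({3-[(benzyloxy)carbonyl]-2-hydroxy-4-methoxy-6-methylbenzoyl}oxy)-3,6-dimethylbenzoate | COc1cc(C)c(C(=O)Oc2c(C)c(C(=O)OCc3ccccc3)c(OCc3ccccc3)c(C)c2OCc2ccccc2)c(O)c1C(=O)OCc1ccccc1 | intermediate
17 | hypothamnolic acid | COc1cc(C)c(C(=O)Oc2c(C)c(C(=O)O)c(O)c(C)c2O)c(O)c1C(=O)O | target

## Step count and least certain steps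

Total: 10 steps. Longest linear sequence: 8 steps (1, 2, 3, 4, 7, 8, 9, 10, from compound 1); the chain branch adds steps 5 and 6.

**Step 8 (key step).** The most likely failure is Claisen-type closure of C2 onto the depside carbonyl, or O-cyclization, each expelling the ring B phenoxide; an aryl ester is a better acyl donor than the alkyl esters of the closest cases. The fallback sets out from 11 and returns at 15. Ring A is closed while the acyl carbon is still a dioxinone: Et3N and then HCl convert 11 by the analogous aldol aromatization (dioxinone C5 onto the methyl ketone) into benzyl 7-hydroxy-2,2,5-trimethyl-4-oxo-4H-1,3-benzodioxine-8-carboxylate F1. Irradiation of F1 at 300 nm in the presence of 6 then releases an o-quinone ketene that 6 captures to give 15.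

**Step 7.** The likely failure is capture of the ketene by the enol oxygen of its own tricarbonyl unit (pyranone formation) before the hindered phenol adds. The fallback sets out from 6 and returns at 13. It places the aryl ester in an acyl donor and keeps the far ketone masked.
- 6 is heated with Meldrum's acid to give the hydrogen malonate 3-{2,4-bis(benzyloxy)-5-[(benzyloxy)carbonyl]-3,6-dimethylphenoxy}-3-oxopropanoic acid F2.
- Oxalyl chloride converts F2 into its acid chloride F3.
- MgCl2 and pyridine (Rathke-type C-acylation) join F3 to benzyl 4-(2-methyl-1,3-dioxolan-2-yl)-3-oxobutanoate F4, itself made by crossed Claisen condensation of ethyl (2-methyl-1,3-dioxolan-2-yl)acetate with the lithium enolate of benzyl acetate. The product is the ketal-masked chain F5.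
- Dilute aqueous acid removes the dioxolane from F5 and gives 13.

**Step 6.** The likely failures are O-acylation, attack through the dioxinone ring carbon, oligomerization of diketene, or premature ring closure of the product enolate. The fallback sets out from 9 and returns at 11. MgCl2 and pyridine C-acylate 9 with (2-methyl-1,3-dioxolan-2-yl)acetyl chloride F6, made from the corresponding acid with oxalyl chloride and pyridine. This gives benzyl 2-(2,2-dimethyl-4-oxo-4H-1,3-dioxin-6-yl)-4-(2-methyl-1,3-dioxolan-2-yl)-3-oxobutanoate F7. Transketalization of F7 in wet acetone with pyridinium p-toluenesulfonate frees the methyl ketone and gives 11.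

**Step 9.** The likely failure is alkylation at the C5 hydroxyl or double alkylation, since both phenols are chelated. The fallback sets out from 11 and returns at 16. It goes through the benzodioxinone F1 of the step 8 fallback, in which the C5 oxygen is held in the acetonide and the C1 hydroxyl is the only free phenol. Methylation of F1 with MeI and K2CO3 gives benzyl 7-methoxy-2,2,5-trimethyl-4-oxo-4H-1,3-benzodioxine-8-carboxylate F8. Photochemical release of its o-quinone ketene in the presence of 6 gives 16.

## Further compounds

F1 | step 8 | benzyl 7-hydroxy-2,2,5-trimethyl-4-oxo-4H-1,3-benzodioxine-8-carboxylate | Cc1cc(O)c(C(=O)OCc2ccccc2)c2OC(C)(C)OC(=O)c12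
F2 | step 7 | 3-{2,4-bis(benzyloxy)-5-[(benzyloxy)carbonyl]-3,6-dimethylphenoxy}-3-oxopropanoic acid | O=C(O)CC(=O)Oc1c(C)c(C(=O)OCc2ccccc2)c(OCc2ccccc2)c(C)c1OCc1ccccc1
F3 | step 7 | benzyl 2,4-bis(benzyloxy)-5-[(3-chloro-3-oxopropanoyl)oxy]-3,6-dimethylbenzoate | O=C(Cl)CC(=O)Oc1c(C)c(C(=O)OCc2ccccc2)c(OCc2ccccc2)c(C)c1OCc1ccccc1
F4 | step 7 | benzyl 4-(2-methyl-1,3-dioxolan-2-yl)-3-oxobutanoate | CC1(CC(=O)CC(=O)OCc2ccccc2)OCCO1
F5 | step 7 | benzyl 2,4-bis(benzyloxy)-5-({4-[(benzyloxy)carbonyl]-6-(2-methyl-1,3-dioxolan-2-yl)-3,5-dioxohexanoyl}oxy)-3,6-dimethylbenzoate | CC1(CC(=O)C(C(=O)OCc2ccccc2)C(=O)CC(=O)Oc2c(C)c(C(=O)OCc3ccccc3)c(OCc3ccccc3)c(C)c2OCc2ccccc2)OCCO1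
F6 | step 6 | (2-methyl-1,3-dioxolan-2-yl)acetyl chloride | CC1(CC(=O)Cl)OCCO1
F7 | step 6 | benzyl 2-(2,2-dimethyl-4-oxo-4H-1,3-dioxin-6-yl)-4-(2-methyl-1,3-dioxolan-2-yl)-3-oxobutanoate | CC1(CC(=O)C(C(=O)OCc2ccccc2)C2=CC(=O)OC(C)(C)O2)OCCO1
F8 | step 9 | benzyl 7-methoxy-2,2,5-trimethyl-4-oxo-4H-1,3-benzodioxine-8-carboxylate | COc1cc(C)c2C(=O)OC(C)(C)Oc2c1C(=O)OCc1ccccc1
A1 | alternative 1 | 5-formyl-2,4-dihydroxy-3,6-dimethylphenyl 3-formyl-2-hydroxy-4-methoxy-6-methylbenzoate | COc1cc(C)c(C(=O)Oc2c(C)c(C=O)c(O)c(C)c2O)c(O)c1C=O
A2 | alternative 1 | 2,4-dihydroxy-3,6-dimethylphenyl 2-hydroxy-4-methoxy-6-methylbenzoate | COc1cc(C)c(C(=O)Oc2c(C)cc(O)c(C)c2O)c(O)c1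
A3 | alternative 2 | benzyl 5-({2-(benzyloxy)-3-[(benzyloxy)carbonyl]-4-methoxy-6-methylbenzoyl}oxy)-2,4-dihydroxy-3,6-dimethylbenzoate | COc1cc(C)c(C(=O)Oc2c(C)c(C(=O)OCc3ccccc3)c(O)c(C)c2O)c(OCc2ccccc2)c1C(=O)OCc1ccccc1
A4 | alternative 2 | 4-(benzyloxy)-3-methyl-2,4-bis(trimethylsilyloxy)buta-1,3-dien-1-yl 2-(benzyloxy)-3-[(benzyloxy)carbonyl]-4-methoxy-6-methylbenzoate | COc1cc(C)c(C(=O)OC=C(O[Si](C)(C)C)C(C)=C(OCc2ccccc2)O[Si](C)(C)C)c(OCc2ccccc2)c1C(=O)OCc1ccccc1
A5 | alternative 2 | benzyl but-2-ynoate | CC#CC(=O)OCc1ccccc1
A6 | alternative 3 | benzyl 2,4-bis(benzyloxy)-5-({3-[(benzyloxy)carbonyl]-2-hydroxy-4-methoxy-6-methylbenzoyl}oxy)-3,6-dimethylbenzoate (identical with 16) | COc1cc(C)c(C(=O)Oc2c(C)c(C(=O)OCc3ccccc3)c(OCc3ccccc3)c(C)c2OCc2ccccc2)c(O)c1C(=O)OCc1ccccc1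
A7 | alternative 3 | benzyl 2,4-bis(benzyloxy)-5-(but-2-ynoyloxy)-3,6-dimethylbenzoate | CC#CC(=O)Oc1c(C)c(C(=O)OCc2ccccc2)c(OCc2ccccc2)c(C)c1OCc1ccccc1
A8 | alternative 3 | benzyl 2-[(benzyloxy)(trimethylsilyloxy)methylidene]-3-methoxybut-3-enoate | C=C(OC)C(C(=O)OCc1ccccc1)=C(OCc1ccccc1)O[Si](C)(C)C
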